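You have 4 questions on two flasks: which form holds most of the G at the end, and how much.

    G + Q → G.Q (k1 = 7.5 L mol⁻¹ s⁻¹)
    G + Q → Z (k2 = 16 L mol⁻¹ s⁻¹)
    Q + Z ⇌ Q.Z (K3 = 110 L mol⁻¹, k3 = 0.26 L mol⁻¹ s⁻¹)
    Q + Z → D (k4 = 1.9 L mol⁻¹ s⁻¹)

the same everywhere: G 20 mM; time 100 s
- beta: Q 18.0 mM
- alpha: Q 54.0 mM

1. which of these there is most of at the end, counted by the G in it, beta (G.Q / Q.Z / D / Z / G)
2. which of these there is most of at the end, counted by the G in it, alpha (G.Q / Q.Z / D / Z / G)
3. the largest of these amounts at the end, in percent of the G charged, beta
4. the largest of these amounts at the end, in percent of the G charged, alpha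

Reckon in fractions of the G charge. Both G steps are first order in G and in Q, so Z takes a fixed share of the G turned over, 0.681 (the selectivity). Each G used takes one Q, and each Z taken on takes one more. Call the sum the Q demand, the equivalents of Q per G charged that turn over all the G and then take on all the Z: 1.68.

Beta charges 0.900 equivalents, below one, so Z stays under 0.613 of the charge and should lead. Alpha charges 2.70, above the demand. In alpha Z then goes on, and the forward split of step 3 and step 4 puts D near 0.599.

The forecast gives Z at 51.5 % in beta and D at 60.3 % in alpha. Its ground for beta is “Q is limiting and runs out by about 40–50 s”.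

The simulation gives Z at 51.6 % in beta and D at 60.4 % in alpha, so the forecast held.

In beta, Q is the limiting reagent: 0.900 equivalents against a demand of 1.68, and 0.0174 % of its charge is left at the end. That running short of Q holds D in beta at 5.19 %; the same run without it reaches 59.3 %.

Now take the neighbour, beta with 12 mM of G. It charges 1.50 equivalents, under the demand, so at least 0.181 of the charge should stay as Z. The computed flask holds Z at 33.6 % and D at 30.8 %, with 10.4 % of its Q still there.

The rate constants are those of an exercise; what happens was integrated by code.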